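Slowness is what the north run shows: the target stands at 20.3% after 0.625 d, yet the last 2.00 d add 2.2 percentage points. Here is the quick number, with its reasoning.

- north: starting material 10 mM; reagent 12 mM; free catalyst 0.20 mM; second catalyst 100 µM; the very flask that is asked about, followed so far
- flask: starting material 10 mM; reagent 12.0 mM; free catalyst 0.20 mM; second catalyst 100 µM; time 8.0 d

north run (percent of the starting material charged): time / d: target / % = 0.625: 20.3; 1.67: 31.0; 3.00: 35.1; 5.00: 37.3

(each reading ± 0.3 percentage points)

- Thursday's: change nothing and wait 4.0 d more
- Monday's: at 8.0 d take out 90% of the target then present, then wait 4.0 d
- Tuesday's: at 8.0 d add free catalyst, 100% of the amount charged, then wait 4.0 d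
- Wednesday's: at 8.0 d add reagent, 50.0% of the amount charged, then wait 4.0 d

- target that was removed still counts
- "the catalyst" is free catalyst with its forms; second catalyst is a second catalyst
- additions bring no volume worth counting

- target, in percent of the starting material first charged, at 8.0 d
- the option that brings most further target ("none" if no option brings more than 2 percentage points) (Thursday's / Monday's / Tuesday's / Wednesday's / none)
- target present, with what was taken out counted in, in percent of the starting material first charged, after Monday's
- target present, with what was taken out counted in, in percent of the starting material first charged, after Wednesday's

The readings show target and nothing else, so a cause of the slowing has to be assumed. This reckoning assumes two uses of reagent: target, first order in reagent, and a rival loss, second order in reagent. Rival over target then equals c(reagent)/a, with a taken as constant. Summed over a charge, the target made is a times the natural logarithm of one plus c(reagent)/a. Taking the last reading as the plateau, 3.73 mM of target from 12 mM of reagent, puts that logarithm near 2. So a = 1.86 mM, the crossover concentration: the reagent level at which both uses run equally fast.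

On this reckoning the north flask stays close to its last reading at 8.0 d. Thursday's, Monday's and Tuesday's add no reagent, so the choice here is Wednesday's. This reckoning gives its new reagent 2.68 mM of target, or 26.8% of the starting material charged.

The forecast gives 38% at 8.0 d, 38.4% after Monday's and 38.4% after Wednesday's. It picks Tuesday's, on the ground that “almost no active catalyst remains”. Here it parts from this reckoning.

The north flask gives 38.0% at 8.0 d. Best is Wednesday's, which ends at 49.1%; the 11 points it brings stand against the reckoned 26.8%. Monday's ends at 38.2%, and Tuesday's brings 0.26 points.

    starting material + free catalyst ⇌ free catalyst + open intermediate (K = 2.00, k = 5100 L mol⁻¹ h⁻¹)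
    second catalyst + open intermediate ⇌ catalyst intermediate (K = 76.0 L mol⁻¹, k = 740 L mol⁻¹ h⁻¹)
    reagent + catalyst intermediate → second catalyst + target (k = 1400 L mol⁻¹ h⁻¹)
    starting material + open intermediate → side product (k = 2.70 L mol⁻¹ h⁻¹)
    2 reagent → homo dimer (k = 6.10 L mol⁻¹ h⁻¹)

In the north flask, reagent goes to homo dimer at 11 times its rate to target at 0.0215 d, and at 0.033 times that rate at 8.00 d. By then reagent, the limiting reagent, stands at 0.32% of its charge, and 4.08 mM of homo dimer has formed. The crossover concentration puts this ratio at 6.45 for the full charge of reagent and at 0.0205 for the reagent standing at 8.00 d. For the neighbour flask charged with 3.0 mM of reagent, it gives 17.9% of target, and that flask holds 20.0% at 8.00 d.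

(Readings and results stem from a simulated flask for an exercise; noise was put on by code.)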